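**Plan**

- Retrosynthesis cuts the C3–O acyl bond (releasing the (Z)-2-(acetoxymethyl)but-2-enoic acid), the isopropenyl C=C (back to a tertiary carbinol) and the C5–acetyl bond (back to an aryl bromide).
- The dihydrofuran ring (O1, C2, C3, C3a, C7a) is then cut at C3a–C3 and at O1–C2, which leaves 4-bromo-3-methoxyphenol and a five-carbon epoxy aldehyde.
- Enabling feature: C3a is ortho to O1 and para to the C6 methoxy group, so it is the most electron-rich ring carbon; C3, C2 and the three isopropenyl carbons are a prenyl unit oxygenated at C3 and C2 exactly as in 3,3-dimethyloxirane-2-carbaldehyde.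
- Forward: prenol to epoxy alcohol to epoxy aldehyde; a one-pot ortho-hydroxyalkylation and epoxide opening closes the only new ring; then acetyl at C5, ester at C3, and dehydration to the isopropenyl group.
- Stereochemistry: C2 comes from the Sharpless epoxidation and is inverted once in the ring closure; C3 comes from chelation-controlled addition to the aldehyde; the side-chain geometry comes from (Z)-2-iodobut-2-en-1-ol by retentive iodine–lithium exchange and carboxylation.

Key step: step 3

Remark on the chemistry: the target is read as the trans (2R,3S) dihydrobenzofuran with a (Z)-enoate (methyl cis to the ester carbonyl); 4-bromo-3-methoxyphenol is chosen as the phenol so that the handle for the acetyl group is present from the start and the para position of the phenolate is blocked; the C2 descriptor changes from S to R in the last step only because the CIP priorities change.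

**Route**

Step 1
Reactants: 1 3-methylbut-2-en-1-ol (prenol)
Product: 2 [(2R)-3,3-dimethyloxiran-2-yl]methanol
Conditions: Ti(OiPr)4 (5 mol%), D-(−)-diisopropyl tartrate (7 mol%), t-BuOOH (anhydrous, isooctane), 4 Å MS, CH2Cl2, −20 °C; non-aqueous work-up, distillation
Reagents that add atoms: tert-butyl hydroperoxide, CC(C)(C)OO
Why: Sharpless asymmetric epoxidation of a primary allylic alcohol is established for prenol, and the titanium complex of the D-(−)-tartrate should deliver oxygen to the alkene face that gives the (R)-epoxy alcohol, which fixes the carbon that becomes C2.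

Step 2
Reactants: 2 [(2R)-3,3-dimethyloxiran-2-yl]methanol
Product: 3 (2S)-3,3-dimethyloxirane-2-carbaldehyde
Conditions: Dess–Martin periodinane, NaHCO3, CH2Cl2, 0 °C to rt; dilution with pentane, filtration through Celite, careful concentration at 0 °C (volatile); used at once as a dry CH2Cl2 solution
Reagents that add atoms: none
Why: Dess–Martin oxidation of a primary alcohol under bicarbonate buffer is mild enough to leave the acid-sensitive trisubstituted epoxide and its stereocenter untouched, the change of descriptor from R to S being only a change of CIP priorities.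

Step 3
Reactants: 4 4-bromo-3-methoxyphenol; 3 (2S)-3,3-dimethyloxirane-2-carbaldehyde
Product: 7 (2S,3S)-5-bromo-2-(2-hydroxypropan-2-yl)-6-methoxy-2,3-dihydro-1-benzofuran-3-ol, via bromomagnesium 4-bromo-3-methoxyphenolate 5 (not isolated), via syn epoxy alcohol magnesium salt 6 (not isolated)
Conditions: EtMgBr (1.0 equiv), Et2O, 0 °C to rt, then solvent exchange to CH2Cl2; 3 (1.1 equiv), −20 °C to rt; then K2CO3 (3 equiv), MeOH, rt; recrystallisation of 7 to raise the enantiomeric purity if needed
Reagents that add atoms: none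
Why: Proposed new method: the magnesium of phenolate 5 should bind the aldehyde oxygen and the epoxide oxygen of 3, and the ortho carbon para to the methoxy group then attacks the carbonyl carbon through a six-membered cyclic transition state (an aldol-type Friedel–Crafts hydroxyalkylation) to form C3a–C3 and, after rearomatisation, adduct 6. The closest known reactions are the ortho-specific, chelation-controlled hydroxyalkylation of bromomagnesium phenolates with alpha-alkoxy aldehydes and the base-mediated cyclisation of ortho-(epoxyprenyl)phenols to 2-(2-hydroxypropan-2-yl)dihydrobenzofurans; joining them in one flask on an epoxy aldehyde is the untested part. Once K2CO3 in methanol has freed the phenoxide, the dihydrofuran ring should close by 5-exo-tet attack of O1 on the secondary epoxide carbon, forming O1–C2. C3 is set by the Cram-chelate geometry, in which the arene reaches the carbonyl face next to the alpha hydrogen and gives the syn (S) carbinol, whereas C2 is the Sharpless-derived epoxide carbon, inverted once by the backside attack, so that the syn adduct becomes the trans (2S,3S) ring. The step needs three selectivities: ortho attack at the carbon para to methoxy (secured by delivery from the magnesium-bound oxygen, by the crowding of the other ortho carbon between two oxygens and by bromine on the para carbon), chelation-controlled facial attack (secured by the donor-free solvent CH2Cl2 and the alpha oxygen of the epoxide), and 5-exo over 6-endo opening (secured by basic closure, which sends the phenoxide to the less substituted epoxide carbon).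

Step 4
Reactants: 7 (2S,3S)-5-bromo-2-(2-hydroxypropan-2-yl)-6-methoxy-2,3-dihydro-1-benzofuran-3-ol; 8 tributyl(1-ethoxyethenyl)stannane
Product: 10 1-[(2S,3S)-3-hydroxy-2-(2-hydroxypropan-2-yl)-6-methoxy-2,3-dihydro-1-benzofuran-5-yl]ethan-1-one, via 5-(1-ethoxyethenyl) enol ether 9 (not isolated)
Conditions: Pd(PPh3)4 (5 mol%), 1,4-dioxane, 100 °C; then 5% aq. oxalic acid, THF, 0 °C
Reagents that add atoms: water, O
Why: Stille coupling of the aryl bromide with the alpha-ethoxyvinylstannane under zerovalent palladium should give enol ether 9, whose hydrolysis under mild acid unmasks the methyl ketone faster than the benzylic alcohol can ionise, and neither stereocenter is involved.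

Step 5
Reactants: 11 (2E)-but-2-enal (crotonaldehyde)
Product: 12 (2Z)-2-iodobut-2-enal
Conditions: I2, K2CO3, DMAP (20 mol%), THF–H2O (1:1), rt
Reagents that add atoms: iodine, II
Why: alpha-Iodination of an enal by a Morita–Baylis–Hillman-type addition–elimination (conjugate addition of DMAP, iodination of the enolate, loss of DMAP) should give the more stable isomer with methyl trans to the formyl group, that is the (Z)-iodoalkene.

Step 6
Reactants: 12 (2Z)-2-iodobut-2-enal
Product: 13 (2Z)-2-iodobut-2-en-1-ol
Conditions: NaBH4, THF–H2O (9:1), 0 °C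
Reagents that add atoms: none
Why: Sodium borohydride reduces the aldehyde by 1,2-addition without touching the vinyl iodide or the alkene geometry.

Step 7
Reactants: 13 (2Z)-2-iodobut-2-en-1-ol
Product: 15 (2Z)-2-(hydroxymethyl)but-2-enoic acid, via lithium (2E)-2-lithiobut-2-en-1-olate 14 (not isolated)
Conditions: 13 added to t-BuLi (3.1 equiv), Et2O, −78 °C; dry CO2, −78 to 0 °C; 1 M HCl, extraction from brine with EtOAc
Reagents that add atoms: carbon dioxide, O=C=O
Why: Iodine–lithium exchange of a vinyl iodide with t-BuLi and carboxylation of the vinyllithium both proceed with retention of alkene geometry, so the methyl group that was cis to iodine should end cis to the carboxyl group.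

Step 8
Reactants: 15 (2Z)-2-(hydroxymethyl)but-2-enoic acid
Product: 16 (2Z)-2-[(acetyloxy)methyl]but-2-enoic acid
Conditions: Ac2O (1.2 equiv), pyridine (2 equiv), CH2Cl2, 0 °C to rt; aqueous work-up, acidic extraction
Reagents that add atoms: acetic anhydride, CC(=O)OC(C)=O
Why: Acetylation of the primary allylic alcohol with acetic anhydride and pyridine is routine, and any mixed anhydride at the carboxyl group is cleaved again in the aqueous work-up.

Step 9
Reactants: 10 1-[(2S,3S)-3-hydroxy-2-(2-hydroxypropan-2-yl)-6-methoxy-2,3-dihydro-1-benzofuran-5-yl]ethan-1-one; 16 (2Z)-2-[(acetyloxy)methyl]but-2-enoic acid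
Product: 18 (2S,3S)-5-acetyl-2-(2-hydroxypropan-2-yl)-6-methoxy-2,3-dihydro-1-benzofuran-3-yl (2Z)-2-[(acetyloxy)methyl]but-2-enoate, via 2,4,6-trichlorobenzoic mixed anhydride 17 (not isolated)
Conditions: 16, 2,4,6-trichlorobenzoyl chloride (1.2 equiv), iPr2NEt (2.5 equiv), toluene, rt; then 10, toluene, 70 °C (no DMAP)
Reagents that add atoms: none
Why: Yamaguchi esterification through the mixed anhydride activates the acid without a nucleophilic catalyst, the usual way to acylate alcohols with angelic-type (Z)-acids without Z to E isomerisation and here also a safeguard against SN2' displacement of the allylic acetate; the secondary C3 alcohol should react while the tertiary alcohol does not, and C3 keeps its configuration because its C–O bond is not broken.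

Step 10
Reactants: 18 (2S,3S)-5-acetyl-2-(2-hydroxypropan-2-yl)-6-methoxy-2,3-dihydro-1-benzofuran-3-yl (2Z)-2-[(acetyloxy)methyl]but-2-enoate
Product: 20 (2R,3S)-5-acetyl-6-methoxy-2-(prop-1-en-2-yl)-2,3-dihydro-1-benzofuran-3-yl (2Z)-2-[(acetyloxy)methyl]but-2-enoate, via tertiary chlorosulfite 19 (not isolated)
Conditions: SOCl2 (1.5 equiv), pyridine, CH2Cl2, −10 to 0 °C
Reagents that add atoms: none
Why: Dehydration of a tertiary alcohol through its chlorosulfite with pyridine as base is the classical conversion of 2-(2-hydroxypropan-2-yl)dihydrobenzofurans into 2-isopropenyl compounds, the E2 elimination taking a methyl hydrogen in preference to the single C2 hydrogen on the oxygen-bearing carbon and leaving both stereocenters intact.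

**Compound list**

1 | 3-methylbut-2-en-1-ol (prenol) | CC(C)=CCO | starting material
2 | [(2R)-3,3-dimethyloxiran-2-yl]methanol | OC[C@H]1OC1(C)C | intermediate
3 | (2S)-3,3-dimethyloxirane-2-carbaldehyde | O=C[C@H]1OC1(C)C | intermediate
4 | 4-bromo-3-methoxyphenol | COc1cc(O)ccc1Br | starting material
5 | bromomagnesium 4-bromo-3-methoxyphenolate | COc1cc(O[Mg]Br)ccc1Br | intermediate
6 | bromomagnesium 4-bromo-2-[(S)-[(2R)-3,3-dimethyloxiran-2-yl](hydroxy)methyl]-5-methoxyphenolate (syn adduct) | COc1cc(O[Mg]Br)c(cc1Br)[C@H](O)[C@H]1OC1(C)C | intermediate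
7 | (2S,3S)-5-bromo-2-(2-hydroxypropan-2-yl)-6-methoxy-2,3-dihydro-1-benzofuran-3-ol | CC(C)(O)[C@H]1Oc2cc(OC)c(Br)cc2[C@@H]1O | intermediate
8 | tributyl(1-ethoxyethenyl)stannane | CCCC[Sn](CCCC)(CCCC)C(=C)OCC | starting material
9 | (2S,3S)-5-(1-ethoxyethenyl)-2-(2-hydroxypropan-2-yl)-6-methoxy-2,3-dihydro-1-benzofuran-3-ol | CC(C)(O)[C@H]1Oc2cc(OC)c(C(=C)OCC)cc2[C@@H]1O | intermediate
10 | 1-[(2S,3S)-3-hydroxy-2-(2-hydroxypropan-2-yl)-6-methoxy-2,3-dihydro-1-benzofuran-5-yl]ethan-1-one | CC(C)(O)[C@H]1Oc2cc(OC)c(C(C)=O)cc2[C@@H]1O | intermediate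
11 | (2E)-but-2-enal (crotonaldehyde) | C/C=C/C=O | starting material
12 | (2Z)-2-iodobut-2-enal | C/C=C(\I)C=O | intermediate
13 | (2Z)-2-iodobut-2-en-1-ol | C/C=C(\I)CO | intermediate
14 | lithium (2E)-2-lithiobut-2-en-1-olate (methyl cis to the C–Li bond) | C/C=C(\[Li])CO[Li] | intermediate
15 | (2Z)-2-(hydroxymethyl)but-2-enoic acid | C/C=C(\C(O)=O)CO | intermediate
16 | (2Z)-2-[(acetyloxy)methyl]but-2-enoic acid | C/C=C(\C(O)=O)COC(C)=O | intermediate
17 | (2Z)-2-[(acetyloxy)methyl]but-2-enoic 2,4,6-trichlorobenzoic anhydride | C/C=C(\C(=O)OC(=O)c1c(Cl)cc(Cl)cc1Cl)COC(C)=O | intermediate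
18 | (2S,3S)-5-acetyl-2-(2-hydroxypropan-2-yl)-6-methoxy-2,3-dihydro-1-benzofuran-3-yl (2Z)-2-[(acetyloxy)methyl]but-2-enoate | CC(C)(O)[C@H]1Oc2cc(OC)c(C(C)=O)cc2[C@@H]1OC(=O)/C(=C\C)COC(C)=O | intermediate
19 | (2S,3S)-5-acetyl-2-{2-[(chlorosulfinyl)oxy]propan-2-yl}-6-methoxy-2,3-dihydro-1-benzofuran-3-yl (2Z)-2-[(acetyloxy)methyl]but-2-enoate | CC(C)(OS(Cl)=O)[C@H]1Oc2cc(OC)c(C(C)=O)cc2[C@@H]1OC(=O)/C(=C\C)COC(C)=O | intermediate
20 | (2R,3S)-5-acetyl-6-methoxy-2-(prop-1-en-2-yl)-2,3-dihydro-1-benzofuran-3-yl (2Z)-2-[(acetyloxy)methyl]but-2-enoate | C=C(C)[C@H]1Oc2cc(OC)c(C(C)=O)cc2[C@@H]1OC(=O)/C(=C\C)COC(C)=O | target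

**Step count**

Total: 10 steps. Longest linear sequence: 6 steps (1 → 2 → 3 → 7 → 10 → 18 → 20; the acid branch 11 → 12 → 13 → 15 → 16 → 18 → 20 is equally long).

**Steps most likely to fail**

Step 3 (the step that carries the proposed new method). Three processes could defeat it: magnesium-promoted opening or rearrangement of the trisubstituted epoxide before the C–C bond forms; weak chelation, so that facial selectivity at the aldehyde erodes and the cis ring isomer appears; and slow arylation because bromine lowers the nucleophilicity of the phenolate. The fallback uses only known reaction types, sets out from 3 and rejoins the route at 7.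
- Commercial 2-bromo-5-methoxyphenol is silylated (TBSCl, imidazole, DMF) to tert-butyl(2-bromo-5-methoxyphenoxy)dimethylsilane F1.
- With magnesium turnings in THF, F1 should give [2-(tert-butyldimethylsilyloxy)-4-methoxyphenyl]magnesium bromide F2.
- Addition of F2 to 3 in Et2O–CH2Cl2 at −78 °C is a Grignard addition to a 2,3-epoxy aldehyde and should be fast enough to outrun opening of the epoxide. It should give (S)-[2-(tert-butyldimethylsilyloxy)-4-methoxyphenyl][(2R)-3,3-dimethyloxiran-2-yl]methanol F3; the syn isomer is separated from any anti isomer by chromatography.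
- Bu4NF in THF removes the silyl group, and the released phenoxide closes the ring by the same 5-exo opening to (2S,3S)-2-(2-hydroxypropan-2-yl)-6-methoxy-2,3-dihydro-1-benzofuran-3-ol F4.
- NBS in MeCN at 0 °C brominates C5 (para to O1, ortho to the methoxy group) and returns 7.

Step 9. The activated (Z)-acyl donor may isomerise to the E isomer, the allylic acetate may be lost by SN2' attack of amine or carboxylate on the activated acrylate, and acylation of the hindered benzylic alcohol may be too slow without a nucleophilic catalyst. The fallback removes the allylic leaving group from the acyl donor and adds the acetate last; it sets out from 15 and 10 and rejoins the route at 18.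
- 15 is silylated twice (TBSCl, imidazole, DMF) to tert-butyldimethylsilyl (2Z)-2-{[(tert-butyldimethylsilyl)oxy]methyl}but-2-enoate F5.
- The silyl ester is cleaved selectively (K2CO3, MeOH–THF–H2O) to (2Z)-2-{[(tert-butyldimethylsilyl)oxy]methyl}but-2-enoic acid F6.
- 1-Chloro-N,N,2-trimethylprop-1-en-1-amine in CH2Cl2 under neutral conditions converts F6 into (2Z)-2-{[(tert-butyldimethylsilyl)oxy]methyl}but-2-enoyl chloride F7.
- F7 acylates 10 (pyridine, CH2Cl2, 0 °C) to (2S,3S)-5-acetyl-2-(2-hydroxypropan-2-yl)-6-methoxy-2,3-dihydro-1-benzofuran-3-yl (2Z)-2-{[(tert-butyldimethylsilyl)oxy]methyl}but-2-enoate F8.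
- HF·pyridine in THF frees (2S,3S)-5-acetyl-2-(2-hydroxypropan-2-yl)-6-methoxy-2,3-dihydro-1-benzofuran-3-yl (2Z)-2-(hydroxymethyl)but-2-enoate F9.
- Ac2O and pyridine at 0 °C acetylate the primary allylic alcohol of F9, not the tertiary one, to give 18.

Step 10. The benzylic acyloxy group may ionise under the dehydrating conditions, with loss of the ester and aromatisation to the benzofuran, or elimination may run toward C2 instead of toward a methyl group. The fallback dehydrates before the ester is in place, on a substrate that carries a poor leaving group at C3; it sets out from 10 and rejoins the route at 20.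
- TESCl and imidazole in DMF at 0 °C silylate only the secondary alcohol, giving 1-[(2S,3S)-2-(2-hydroxypropan-2-yl)-6-methoxy-3-[(triethylsilyl)oxy]-2,3-dihydro-1-benzofuran-5-yl]ethan-1-one F10.
- Methyl N-(triethylammoniosulfonyl)carbamate (Burgess reagent) in toluene at 50 °C should form the tertiary N-(methoxycarbonyl)sulfamate triethylammonium salt F11.
- Syn elimination of F11 should give 1-[(2R,3S)-6-methoxy-2-(prop-1-en-2-yl)-3-[(triethylsilyl)oxy]-2,3-dihydro-1-benzofuran-5-yl]ethan-1-one F12.
- Bu4NF buffered with acetic acid in THF gives 1-[(2R,3S)-3-hydroxy-6-methoxy-2-(prop-1-en-2-yl)-2,3-dihydro-1-benzofuran-5-yl]ethan-1-one F13.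
- F13 is esterified with 16 through mixed anhydride 17 under the conditions of step 9 to give 20.

Further compounds
F1 | step 3 | tert-butyl(2-bromo-5-methoxyphenoxy)dimethylsilane | COc1ccc(Br)c(O[Si](C)(C)C(C)(C)C)c1
F2 | step 3 | [2-(tert-butyldimethylsilyloxy)-4-methoxyphenyl]magnesium bromide | COc1ccc([Mg]Br)c(O[Si](C)(C)C(C)(C)C)c1
F3 | step 3 | (S)-[2-(tert-butyldimethylsilyloxy)-4-methoxyphenyl][(2R)-3,3-dimethyloxiran-2-yl]methanol | COc1ccc([C@H](O)[C@H]2OC2(C)C)c(O[Si](C)(C)C(C)(C)C)c1
F4 | step 3 | (2S,3S)-2-(2-hydroxypropan-2-yl)-6-methoxy-2,3-dihydro-1-benzofuran-3-ol | CC(C)(O)[C@H]1Oc2cc(OC)ccc2[C@@H]1O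
F5 | step 9 | tert-butyldimethylsilyl (2Z)-2-{[(tert-butyldimethylsilyl)oxy]methyl}but-2-enoate | C/C=C(\C(=O)O[Si](C)(C)C(C)(C)C)CO[Si](C)(C)C(C)(C)C
F6 | step 9 | (2Z)-2-{[(tert-butyldimethylsilyl)oxy]methyl}but-2-enoic acid | C/C=C(\C(O)=O)CO[Si](C)(C)C(C)(C)C
F7 | step 9 | (2Z)-2-{[(tert-butyldimethylsilyl)oxy]methyl}but-2-enoyl chloride | C/C=C(\C(Cl)=O)CO[Si](C)(C)C(C)(C)C
F8 | step 9 | (2S,3S)-5-acetyl-2-(2-hydroxypropan-2-yl)-6-methoxy-2,3-dihydro-1-benzofuran-3-yl (2Z)-2-{[(tert-butyldimethylsilyl)oxy]methyl}but-2-enoate | CC(C)(O)[C@H]1Oc2cc(OC)c(C(C)=O)cc2[C@@H]1OC(=O)/C(=C\C)CO[Si](C)(C)C(C)(C)C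
F9 | step 9 | (2S,3S)-5-acetyl-2-(2-hydroxypropan-2-yl)-6-methoxy-2,3-dihydro-1-benzofuran-3-yl (2Z)-2-(hydroxymethyl)but-2-enoate | CC(C)(O)[C@H]1Oc2cc(OC)c(C(C)=O)cc2[C@@H]1OC(=O)/C(=C\C)CO
F10 | step 10 | 1-[(2S,3S)-2-(2-hydroxypropan-2-yl)-6-methoxy-3-[(triethylsilyl)oxy]-2,3-dihydro-1-benzofuran-5-yl]ethan-1-one | CC(C)(O)[C@H]1Oc2cc(OC)c(C(C)=O)cc2[C@@H]1O[Si](CC)(CC)CC
F11 | step 10 | triethylammonium 2-[(2S,3S)-5-acetyl-6-methoxy-3-[(triethylsilyl)oxy]-2,3-dihydro-1-benzofuran-2-yl]propan-2-yl N-(methoxycarbonyl)sulfamate | CC(C)(OS(=O)(=O)[N-]C(=O)OC)[C@H]1Oc2cc(OC)c(C(C)=O)cc2[C@@H]1O[Si](CC)(CC)CC.CC[NH+](CC)CC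
F12 | step 10 | 1-[(2R,3S)-6-methoxy-2-(prop-1-en-2-yl)-3-[(triethylsilyl)oxy]-2,3-dihydro-1-benzofuran-5-yl]ethan-1-one | C=C(C)[C@H]1Oc2cc(OC)c(C(C)=O)cc2[C@@H]1O[Si](CC)(CC)CC
F13 | step 10 | 1-[(2R,3S)-3-hydroxy-6-methoxy-2-(prop-1-en-2-yl)-2,3-dihydro-1-benzofuran-5-yl]ethan-1-one | C=C(C)[C@H]1Oc2cc(OC)c(C(C)=O)cc2[C@@H]1O
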